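**Retrosynthetic overview**
- The strategy rests on the 1,4-benzoquinone ring C1(=O)–C2(Me)=C3(OAr)–C4(=O)–C5(iPr)=C6(H). It is cut at C1–C2 and C3–C4 into a four-carbon diacyl unit C4–C5=C6–C1 (isopropylmaleoyl held on cobalt) and the two-carbon unit C2≡C3 of a 1-aryloxypropyne that already carries the hindered aryl–O bond.
- The diacyl cobalt unit comes from 3-isopropylcyclobutenedione (dichloroketene [2+2] with 3-methylbut-1-yne, then hydrolysis), cobalt(I) insertion into its CO–CO bond and exchange to the dimethylglyoxime/pyridine complex.
- The ynol ether comes from the dimer phenol via its dichlorovinyl ether (trichloroethylene), elimination to the lithium acetylide and C-methylation.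
- The dimer phenol is cut at the diaryl ether C–O bond: Ullmann coupling of 4-methoxythymol with its own 6-iodo O-benzyl derivative; 4-methoxythymol comes from thymol by para-bromination and copper-catalysed methoxylation.
- Ring order: both benzene rings come from thymol; the cyclobutene ring (step 1) becomes the cobaltacycle (step 3); the quinone ring is the only ring of the target that is built, and it is closed last.

Key step: step 13

Remark: the target has no stereocentre and the diaryl ether axes are taken as freely rotating, so it is achiral and no stereochemical control is needed.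

**Step 1**
Reactants: 1 3-methylbut-1-yne; 2 trichloroacetyl chloride
Product: 4 4,4-dichloro-3-isopropylcyclobut-2-en-1-one, via dichloroketene 3 (not isolated)
Conditions: Zn–Cu, Et2O/DME, 0 °C to rt, cold condenser
Reagents that add atoms: none
Why: Zinc dechlorination of 2 generates dichloroketene, which undergoes thermal [2+2] cycloaddition with the terminal alkyne, the ketene carbonyl carbon bonding to the unsubstituted alkyne carbon so that isopropyl ends on C3 next to CCl2.

**Step 2**
Reactants: 4 4,4-dichloro-3-isopropylcyclobut-2-en-1-one
Product: 5 3-isopropylcyclobut-3-ene-1,2-dione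
Conditions: conc. H2SO4, 50 °C; then ice/H2O
Reagents that add atoms: water, O
Why: Acid hydrolysis of the allylic gem-dichloride through the chlorine-stabilised cyclobutenyl cation unmasks the second carbonyl, the standard conversion of 4,4-dichlorocyclobutenones into cyclobutenediones.

**Step 3**
Reactants: 5 3-isopropylcyclobut-3-ene-1,2-dione
Product: 6 chloro(2-isopropylmaleoyl)bis(triphenylphosphine)cobalt(III) (3-isopropyl-1-cobaltacyclopent-3-ene-2,5-dione)
Conditions: ClCo(PPh3)3 (1.0 equiv), PhMe, rt, Ar
Reagents that add atoms: chlorotris(triphenylphosphine)cobalt(I), Cl[Co-3]([P+](c1ccccc1)(c1ccccc1)c1ccccc1)([P+](c1ccccc1)(c1ccccc1)c1ccccc1)[P+](c1ccccc1)(c1ccccc1)c1ccccc1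
Why: Oxidative addition of cobalt(I) into the strained bond between the two carbonyl carbons of the cyclobutenedione should give the five-membered diacyl cobalt(III) metallacycle with loss of one phosphine, and only one isomer is possible.

**Step 4**
Reactants: 6 chloro(2-isopropylmaleoyl)bis(triphenylphosphine)cobalt(III)
Product: 7 chloro(dimethylglyoxime-N,N')(pyridine)(2-isopropylmaleoyl)cobalt(III)
Conditions: dimethylglyoxime (1.1 equiv), pyridine, rt
Reagents that add atoms: dimethylglyoxime, CC(=NO)C(C)=NO; pyridine, c1ccncc1
Why: Ligand substitution of the two phosphines by chelating dimethylglyoxime and pyridine should give the air-stable octahedral complex, the form of maleoylcobalt reagent that reacts with alkynes under Lewis acid promotion.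

**Step 5**
Reactants: 8 thymol
Product: 9 4-bromothymol (4-bromo-2-isopropyl-5-methylphenol)
Conditions: NBS (1.0 equiv), MeCN, 0 °C to rt
Reagents that add atoms: N-bromosuccinimide, O=C1CCC(=O)N1Br
Why: Electrophilic aromatic bromination of thymol goes para to the hydroxyl group, a known selective halogenation of this phenol.

**Step 6**
Reactants: 9 4-bromothymol
Product: 10 4-methoxythymol (2-isopropyl-4-methoxy-5-methylphenol)
Conditions: NaOMe (5 equiv), CuI (0.2 equiv), MeOH/DMF, 110 °C, N2; then aq. HCl
Reagents that add atoms: sodium methoxide, C[O-].[Na+]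
Why: Copper-catalysed Ullmann-type methoxylation of the aryl bromide tolerates the free phenol as its phenoxide, as in the usual conversion of bromophenols into methoxyphenols.

**Step 7**
Reactants: 10 4-methoxythymol
Product: 11 2-iodo-6-isopropyl-4-methoxy-3-methylphenol
Conditions: NIS (1.05 equiv), TsOH (cat.), MeCN, 0 °C, dark
Reagents that add atoms: N-iodosuccinimide, O=C1CCC(=O)N1I
Why: Electrophilic aromatic iodination goes to the only free position ortho to the strongly activating OH, since the other open position is ortho only to OMe and is shielded by the isopropyl group.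

**Step 8**
Reactants: 11 2-iodo-6-isopropyl-4-methoxy-3-methylphenol
Product: 12 2-(benzyloxy)-3-iodo-1-isopropyl-5-methoxy-4-methylbenzene
Conditions: BnBr, K2CO3, DMF, 50 °C
Reagents that add atoms: benzyl bromide, BrCc1ccccc1
Why: Williamson etherification masks the phenol for the coupling with a group that is later removed by hydrogenolysis without touching the methyl or diaryl ethers.

**Step 9**
Reactants: 12 2-(benzyloxy)-3-iodo-1-isopropyl-5-methoxy-4-methylbenzene; 10 4-methoxythymol
Product: 13 2-(benzyloxy)-1-isopropyl-3-(2-isopropyl-4-methoxy-5-methylphenoxy)-5-methoxy-4-methylbenzene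
Conditions: 10 (1.3 equiv), CuI (0.2 equiv), picolinic acid (0.4 equiv), K3PO4 (2 equiv), DMSO, 100 °C, Ar
Reagents that add atoms: none
Why: Ullmann diaryl ether coupling under copper/picolinate catalysis, conditions suited to ortho-substituted phenols and ortho-substituted aryl iodides, joins the electron-rich phenoxide of 10 to the only carbon–halogen bond present.

**Step 10**
Reactants: 13 2-(benzyloxy)-1-isopropyl-3-(2-isopropyl-4-methoxy-5-methylphenoxy)-5-methoxy-4-methylbenzene
Product: 14 dimer phenol, 6-isopropyl-2-(2-isopropyl-4-methoxy-5-methylphenoxy)-4-methoxy-3-methylphenol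
Conditions: H2 (1 atm), 10% Pd/C, EtOAc/EtOH, rt
Reagents that add atoms: none
Why: Catalytic hydrogenolysis cleaves only the benzyl ether, because aryl methyl ethers and the diaryl ether are inert under these conditions.

**Step 11**
Reactants: 14 dimer phenol; 15 trichloroethylene
Product: 17 (E)-1,2-dichlorovinyl ether of the dimer phenol, via dichloroacetylene 16 (not isolated)
Conditions: 15 (1.5 equiv), Cs2CO3 (1.5 equiv), DMF, 60 °C
Reagents that add atoms: none
Why: Base-induced dehydrochlorination of 15 to dichloroacetylene and anti addition of the phenoxide across it is the standard preparation of aryl (E)-1,2-dichlorovinyl ethers, and the small linear electrophile should tolerate the flanked phenoxide.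

**Step 12**
Reactants: 17 (E)-1,2-dichlorovinyl ether of the dimer phenol
Product: 19 prop-1-ynyl ether of the dimer phenol, via lithium aryloxyacetylide 18 (not isolated)
Conditions: n-BuLi (2.3 equiv), THF, −78 to −40 °C; then MeI (3 equiv), HMPA, −78 °C to rt; chromatography on Et3N-deactivated silica
Reagents that add atoms: iodomethane, CI
Why: Vinyl deprotonation, β-elimination of LiCl and chlorine–lithium exchange should give the lithium aryloxyacetylide, which is C-methylated by MeI in the presence of HMPA, the established route from dichlorovinyl ethers to 1-alkoxy- and 1-aryloxyalkynes.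

**Step 13**
Reactants: 7 chloro(dimethylglyoxime-N,N')(pyridine)(2-isopropylmaleoyl)cobalt(III); 19 prop-1-ynyl ether of the dimer phenol
Product: 20 target quinone, 3-[6-isopropyl-2-(2-isopropyl-4-methoxy-5-methylphenoxy)-4-methoxy-3-methylphenoxy]-5-isopropyl-2-methylcyclohexa-2,5-diene-1,4-dione
Conditions: 7 (1.3 equiv), BF3·OEt2 (1.1 equiv), CH2Cl2, 4 Å MS, −40 °C; then 19 added slowly, −40 °C to rt; air, SiO2
Reagents that add atoms: none
Why: Proposed new method: the closest known reaction is the Lewis-acid-promoted benzoquinone synthesis from maleoylcobalt dimethylglyoxime complexes and alkyl-, aryl- or ester-substituted alkynes, here extended to a 1-aryloxyalkyne, which has not been used as the alkyne partner. BF3 is expected to bind the acyl oxygen on C1 of 7, which lies beside the ring CH and is both the less hindered and, as the carbonyl of a β-alkyl enone, the more basic one, so that C1 becomes electrophilic; the methyl-bearing carbon of the ynol ether, its nucleophilic terminus, attacks C1 (bond C1–C2) and the aryloxy-stabilised ketenium carbon C3 is captured by cobalt to give a seven-membered cobaltacycle. Reductive elimination between the vinyl carbon C3 and the second acyl carbon C4, the one beside the isopropyl-bearing carbon, forms C3–C4 and closes the six-membered quinone ring, a formal [4+2] of the diacyl cobalt unit with the alkyne that releases cobalt(I). No stereocentre is formed. The step needs head-to-tail regiochemistry, which rests on the match between the strong polarisation of the ynol ether and the preferred site of Lewis acid activation. Precomplexation of BF3 with 7 at low temperature before slow addition of 19 keeps free acid away from the acid-sensitive ynol ether, and brief exposure to air on work-up should return any hydroquinone formed by cobalt(I) to the quinone.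

**Compound list**
1 | 3-methylbut-1-yne | CC(C)C#C | starting material
2 | trichloroacetyl chloride | O=C(Cl)C(Cl)(Cl)Cl | starting material
3 | dichloroketene | O=C=C(Cl)Cl | intermediate
4 | 4,4-dichloro-3-isopropylcyclobut-2-en-1-one | O=C1C=C(C(C)C)C1(Cl)Cl | intermediate
5 | 3-isopropylcyclobut-3-ene-1,2-dione | O=C1C=C(C(C)C)C1=O | intermediate
6 | chloro(2-isopropylmaleoyl)bis(triphenylphosphine)cobalt(III), dative P–Co bonds written charge-separated | O=C1C=C(C(C)C)C(=O)[Co-2]1(Cl)([P+](c2ccccc2)(c2ccccc2)c2ccccc2)[P+](c2ccccc2)(c2ccccc2)c2ccccc2 | intermediate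
7 | chloro(dimethylglyoxime-N,N')(pyridine)(2-isopropylmaleoyl)cobalt(III), dative N–Co bonds written charge-separated | CC(C)C1=CC(=O)[Co-3]2(Cl)([n+]3ccccc3)([N+](O)=C(C)C(C)=[N+]2O)C1=O | intermediate
8 | thymol (2-isopropyl-5-methylphenol) | Cc1ccc(C(C)C)c(O)c1 | starting material
9 | 4-bromothymol (4-bromo-2-isopropyl-5-methylphenol) | Cc1cc(O)c(C(C)C)cc1Br | intermediate
10 | 4-methoxythymol (2-isopropyl-4-methoxy-5-methylphenol) | COc1cc(C(C)C)c(O)cc1C | intermediate
11 | 2-iodo-6-isopropyl-4-methoxy-3-methylphenol | COc1cc(C(C)C)c(O)c(I)c1C | intermediate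
12 | 2-(benzyloxy)-3-iodo-1-isopropyl-5-methoxy-4-methylbenzene | COc1cc(C(C)C)c(OCc2ccccc2)c(I)c1C | intermediate
13 | 2-(benzyloxy)-1-isopropyl-3-(2-isopropyl-4-methoxy-5-methylphenoxy)-5-methoxy-4-methylbenzene | COc1cc(C(C)C)c(Oc2c(C)c(OC)cc(C(C)C)c2OCc2ccccc2)cc1C | intermediate
14 | dimer phenol, 6-isopropyl-2-(2-isopropyl-4-methoxy-5-methylphenoxy)-4-methoxy-3-methylphenol | COc1cc(C(C)C)c(Oc2c(C)c(OC)cc(C(C)C)c2O)cc1C | intermediate
15 | trichloroethylene | ClC=C(Cl)Cl | starting material
16 | dichloroacetylene | ClC#CCl | intermediate
17 | (E)-1,2-dichlorovinyl ether of the dimer phenol | COc1cc(C(C)C)c(Oc2c(C)c(OC)cc(C(C)C)c2O/C(Cl)=C\Cl)cc1C | intermediate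
18 | lithium aryloxyacetylide of the dimer phenol | [Li]C#COc1c(C(C)C)cc(OC)c(C)c1Oc1cc(C)c(OC)cc1C(C)C | intermediate
19 | prop-1-ynyl ether of the dimer phenol | CC#COc1c(C(C)C)cc(OC)c(C)c1Oc1cc(C)c(OC)cc1C(C)C | intermediate
20 | target quinone, 3-[6-isopropyl-2-(2-isopropyl-4-methoxy-5-methylphenoxy)-4-methoxy-3-methylphenoxy]-5-isopropyl-2-methylcyclohexa-2,5-diene-1,4-dione | COc1cc(C(C)C)c(Oc2c(C)c(OC)cc(C(C)C)c2OC2=C(C)C(=O)C=C(C(C)C)C2=O)cc1C | target

**Step count and risks**
Total step count: 13. Longest linear sequence: 9 steps (thymol 8 to target 20, steps 5–13); the cobalt branch (steps 1–4) joins at step 13.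

Steps most likely to fail:

1. Step 13 (proposed new method). The alkyne may be taken up with the reverse orientation. The ynol ether may be hydrated or oligomerised by the Lewis acid before it meets the acyl carbon. The ketenium intermediate may be captured by the acyl oxygen instead of cobalt, which leads to ring-opened ester products. Fallback by known addition–elimination chemistry: setting out from 10, bromination ortho to OH (NBS, MeCN, 0 °C) would give 2-bromo-6-isopropyl-4-methoxy-3-methylphenol F1. Oxidative demethylation (CAN, MeCN/H2O, 0 °C) would give 3-bromo-5-isopropyl-2-methyl-1,4-benzoquinone F2. The caesium phenoxide of 14 (Cs2CO3, MeCN, rt) would then displace bromide from F2 by conjugate addition–elimination, which fixes the position of the aryloxy group by the position of bromine, and the route is rejoined at target 20.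

2. Step 9. Oxidative addition and C–O bond formation at the di-ortho-substituted, electron-rich aryl iodide may be slower than protodeiodination and homocoupling. Fallback by metal-free aryl transfer from iodine(III) with the roles of the two rings reversed: setting out from 12, iodine–lithium exchange (n-BuLi, THF, −78 °C) would give the aryllithium F3, which is trapped with B(OMe)3 as the dimethyl arylboronate F4 and oxidised in the same flask (H2O2, NaOH) to 2-(benzyloxy)-3-isopropyl-5-methoxy-6-methylphenol F5. Commercial 5-isopropyl-2-methylanisole (carvacrol methyl ether) with I2, mCPBA and TsOH would give the symmetric bis(2-isopropyl-4-methoxy-5-methylphenyl)iodonium tosylate F6, iodine entering para to OMe. The potassium phenoxide of F5 (t-BuOK, THF, rt to 50 °C) would be arylated by F6 through ligand coupling on iodine, a process that tolerates ortho substituents on both partners, and the route is rejoined at 13.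

3. Step 12. C-Methylation of the lithium aryloxyacetylide may be incomplete, protonation on work-up would then give the terminal ynol ether, and the product may be lost on acidic silica. Fallback that builds the ynol ether by copper-catalysed vinylation and elimination: setting out from 14, coupling with 1,1-dibromoprop-1-ene (CuI, 2,2'-bipyridine, K3PO4, PhMe, 110 °C) at the less hindered C–Br bond would give the (Z)-1-bromoprop-1-enyl ether of the dimer phenol F7. Anti elimination of HBr (t-BuOK, THF, rt) would then rejoin the route at 19.

**Further compounds**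
F1 | step 13 | 2-bromo-6-isopropyl-4-methoxy-3-methylphenol | COc1cc(C(C)C)c(O)c(Br)c1C
F2 | step 13 | 3-bromo-5-isopropyl-2-methylcyclohexa-2,5-diene-1,4-dione | O=C1C(Br)=C(C)C(=O)C=C1C(C)C
F3 | step 9 | [2-(benzyloxy)-3-isopropyl-5-methoxy-6-methylphenyl]lithium | COc1cc(C(C)C)c(OCc2ccccc2)c([Li])c1C
F4 | step 9 | dimethyl [2-(benzyloxy)-3-isopropyl-5-methoxy-6-methylphenyl]boronate | COc1cc(C(C)C)c(OCc2ccccc2)c(B(OC)OC)c1C
F5 | step 9 | 2-(benzyloxy)-3-isopropyl-5-methoxy-6-methylphenol | COc1cc(C(C)C)c(OCc2ccccc2)c(O)c1C
F6 | step 9 | bis(2-isopropyl-4-methoxy-5-methylphenyl)iodonium 4-toluenesulfonate | COc1cc(C(C)C)c([I+]c2cc(C)c(OC)cc2C(C)C)cc1C.Cc1ccc(cc1)S(=O)(=O)[O-]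
F7 | step 12 | (Z)-1-bromoprop-1-enyl ether of the dimer phenol | C/C=C(/Oc1c(C(C)C)cc(OC)c(C)c1Oc1cc(C)c(OC)cc1C(C)C)Br
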